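**Strategy.** The route rests on cutting the C4–C5 bond of the 2-alkylidene-2,5-dihydrofuran (ring atoms O1, C2 with its two methyl groups, C3, C4, C5; exocyclic carbon C6 bearing the formyl group). C5 is at once the enol-ether carbon and the β-carbon of the enal C5=C6–CHO, so it accepts an alkenylpalladium species and still carries the hydrogen needed for β-hydride elimination. The key step is a 5-exo-trig Heck cyclisation of a tertiary (Z)-3-iodoallyl enol ether of a 2-substituted malonaldehyde: it closes the ring, delivers the cis C3=C4 alkene and restores the push–pull C5=C6 double bond in one operation. The two stereocentres come from an Ireland–Claisen rearrangement.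

Key step: step 11

Assumption: the target is treated in the open-chain aldehyde–acid form drawn; a reversible lactol between the carboxylic acid and the 2-oxoethyl aldehyde would not change the route.

Step 1
Reactants: 1 2-(3-chloropropyl)-2-methyl-1,3-dioxolane; 2 diketene (4-methylideneoxetan-2-one)
Product: 4 3-methylidene-6-(2-methyl-1,3-dioxolan-2-yl)hexanoic acid, via Grignard reagent 3 (not isolated)
Conditions: Mg, THF, 50 °C; then 2, NiCl2 (5 mol %), THF, −20 → 0 °C; aq. citric acid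
Reagents that add atoms: none
Why: Nickel-catalysed ring-opening cross-coupling of diketene with a Grignard reagent (cleavage of the vinylic C–O bond) is an established one-step entry to 3-methylidene alkanoic acids, and the dioxolane keeps the ketone inert here and in the later enolate step.

Step 2
Reactants: 5 (S)-but-3-en-2-ol; 6 4,4-diethoxybut-1-ene
Product: 7 (2S,3E)-6,6-diethoxyhex-3-en-2-ol
Conditions: second-generation Grubbs catalyst (H2IMes)(PCy3)Cl2Ru=CHPh (3 mol %), 6 (3 equiv), CH2Cl2, 40 °C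
Reagents that add atoms: none
Why: Olefin cross-metathesis of a secondary allylic alcohol with an unhindered terminal alkene should give the E-alkene, and the carbinol stereocentre bought in with 5 is not touched.

Step 3
Reactants: 4 3-methylidene-6-(2-methyl-1,3-dioxolan-2-yl)hexanoic acid; 7 (2S,3E)-6,6-diethoxyhex-3-en-2-ol
Product: 8 (2S,3E)-6,6-diethoxyhex-3-en-2-yl 3-methylidene-6-(2-methyl-1,3-dioxolan-2-yl)hexanoate
Conditions: DCC, DMAP (10 mol %), CH2Cl2, 0 → 25 °C
Reagents that add atoms: none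
Why: Steglich esterification at low temperature should acylate the secondary allylic alcohol with retention at the carbinol carbon and without moving the 3-methylidene double bond into conjugation.

Step 4
Reactants: 8 (2S,3E)-6,6-diethoxyhex-3-en-2-yl 3-methylidene-6-(2-methyl-1,3-dioxolan-2-yl)hexanoate
Product: 11 (2R,3R,4E)-3-(2,2-diethoxyethyl)-2-[5-(2-methyl-1,3-dioxolan-2-yl)pent-1-en-2-yl]hex-4-enoic acid, via silyl ketene acetal 9 (not isolated), via trimethylsilyl ester 10 (not isolated)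
Conditions: LDA (LiN(iPr)2), THF–DMPU, −78 °C; TMSCl/Et3N, −78 → 25 °C; then aq. citric acid
Reagents that add atoms: none
Why: Ireland–Claisen rearrangement: LDA in THF–DMPU should give the Z(O) lithium dienolate (alkenyl group cis to O–Li), and its silyl ketene acetal 9 rearranges through a chair transition state with the carbinol methyl group equatorial, so that the S centre of 8 is relayed into the 2R,3R (syn) acid bearing an E-propenyl group.

Step 5
Reactants: 11 (2R,3R,4E)-3-(2,2-diethoxyethyl)-2-[5-(2-methyl-1,3-dioxolan-2-yl)pent-1-en-2-yl]hex-4-enoic acid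
Product: 12 2-(trimethylsilyl)ethyl (2R,3R,4E)-3-(2,2-diethoxyethyl)-2-[5-(2-methyl-1,3-dioxolan-2-yl)pent-1-en-2-yl]hex-4-enoate
Conditions: 2-(trimethylsilyl)ethanol, PPh3, DIAD, THF, 0 → 25 °C
Reagents that add atoms: 2-(trimethylsilyl)ethanol C[Si](C)(C)CCO
Why: Mitsunobu esterification activates the primary alcohol and not the acid, so the epimerisable, deconjugated α-centre is never part of an acylating intermediate.

Step 6
Reactants: 12 2-(trimethylsilyl)ethyl (2R,3R,4E)-3-(2,2-diethoxyethyl)-2-[5-(2-methyl-1,3-dioxolan-2-yl)pent-1-en-2-yl]hex-4-enoate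
Product: 13 2-(trimethylsilyl)ethyl (2R,3R)-3-(2,2-diethoxyethyl)-2-[5-(2-methyl-1,3-dioxolan-2-yl)pent-1-en-2-yl]pent-4-enoate
Conditions: ethylene (5 bar), second-generation Hoveyda–Grubbs catalyst (H2IMes)Cl2Ru=CH(C6H4-2-OiPr) (5 mol %), toluene, 50 °C
Reagents that add atoms: ethylene C=C
Why: Ethenolysis (cross-metathesis with ethylene) should trim the E-propenyl group to a vinyl group, while the 1,1-disubstituted alkene can only undergo degenerate exchange and a ring-closing event would need a cyclobutene.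

Step 7
Reactants: 13 2-(trimethylsilyl)ethyl (2R,3R)-3-(2,2-diethoxyethyl)-2-[5-(2-methyl-1,3-dioxolan-2-yl)pent-1-en-2-yl]pent-4-enoate
Product: 14 2-(trimethylsilyl)ethyl (2R,3S)-5,5-diethoxy-2-[5-(2-methyl-1,3-dioxolan-2-yl)pent-1-en-2-yl]-3-(2-oxoethyl)pentanoate
Conditions: PdCl2(PhCN)2 (10 mol %), CuCl2·2H2O (10 mol %), AgNO2 (5 mol %), t-BuOH/MeNO2, O2 (1 atm), 25 °C
Reagents that add atoms: dioxygen O=O
Why: Nitrite-modified, aldehyde-selective Wacker oxidation should oxidise the monosubstituted vinyl group at its terminal carbon, helped by the branched allylic position, and leave the 1,1-disubstituted alkene alone.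

Step 8
Reactants: 14 2-(trimethylsilyl)ethyl (2R,3S)-5,5-diethoxy-2-[5-(2-methyl-1,3-dioxolan-2-yl)pent-1-en-2-yl]-3-(2-oxoethyl)pentanoate
Product: 15 2-(trimethylsilyl)ethyl (2R,3S)-3-[(E)-1-(dimethylamino)-3-oxoprop-1-en-2-yl]-5,5-diethoxy-2-[5-(2-methyl-1,3-dioxolan-2-yl)pent-1-en-2-yl]pentanoate
Conditions: t-BuOCH(NMe2)2, toluene, 60 °C
Reagents that add atoms: tert-butoxybis(dimethylamino)methane CN(C)C(OC(C)(C)C)N(C)C
Why: Aminomethylenation with Bredereck's reagent should take place at the only activated CH2 group (α to the aldehyde) and give the 2-substituted 3-(dimethylamino)acrolein, a protected malonaldehyde.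

Step 9
Reactants: 16 ethyl (Z)-3-iodoacrylate
Product: 17 (Z)-4-iodo-2-methylbut-3-en-2-ol
Conditions: MeMgBr (2.5 equiv), THF, −78 → 0 °C; aq. NH4Cl
Reagents that add atoms: methylmagnesium bromide C[Mg]Br
Why: Double Grignard addition to the ester at low temperature should give the tertiary alcohol with the Z-iodoalkene intact.

Step 10
Reactants: 15 2-(trimethylsilyl)ethyl (2R,3S)-3-[(E)-1-(dimethylamino)-3-oxoprop-1-en-2-yl]-5,5-diethoxy-2-[5-(2-methyl-1,3-dioxolan-2-yl)pent-1-en-2-yl]pentanoate; 17 (Z)-4-iodo-2-methylbut-3-en-2-ol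
Product: 21 2-(trimethylsilyl)ethyl (2R,3S)-5,5-diethoxy-3-[(E)-1-{[(3Z)-4-iodo-2-methylbut-3-en-2-yl]oxy}-3-oxoprop-1-en-2-yl]-2-[5-(2-methyl-1,3-dioxolan-2-yl)pent-1-en-2-yl]pentanoate, via chloroiminium chloride 18 (not isolated), via sodium alkoxide 19 (not isolated), via alkoxyiminium chloride 20 (not isolated)
Conditions: (COCl)2, CH2Cl2, −20 °C; then 19 (from 17, NaH, THF, 0 °C), −78 → 0 °C; then sat. aq. NaHCO3, 25 °C
Reagents that add atoms: water O
Why: Vinylogous Vilsmeier activation of the enaminal gives a 3-chloropropeniminium salt that should undergo addition–elimination (nucleophilic vinylic substitution) by the tertiary alkoxide, and bicarbonate hydrolysis of the iminium then leaves the E-configured β-alkoxy enal, the isomer with the alkoxy group trans to the formyl group being the more stable one.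

Step 11
Reactants: 21 2-(trimethylsilyl)ethyl (2R,3S)-5,5-diethoxy-3-[(E)-1-{[(3Z)-4-iodo-2-methylbut-3-en-2-yl]oxy}-3-oxoprop-1-en-2-yl]-2-[5-(2-methyl-1,3-dioxolan-2-yl)pent-1-en-2-yl]pentanoate
Product: 23 2-(trimethylsilyl)ethyl (2R,3S)-3-[(1E)-1-(5,5-dimethylfuran-2(5H)-ylidene)-2-oxoethyl]-5,5-diethoxy-2-[5-(2-methyl-1,3-dioxolan-2-yl)pent-1-en-2-yl]pentanoate, via Z isomer 22 (not isolated)
Conditions: Pd(OAc)2 (10 mol %), PPh3 (25 mol %), Ag2CO3 (1.5 equiv), MeCN, 70 °C
Reagents that add atoms: none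
Why: Oxidative addition of zerovalent palladium into the Z-alkenyl iodide gives an alkenylpalladium iodide whose syn carbopalladation of the C5=C6 enol-ether double bond puts C4 on C5 and palladium on C6 (α to the aldehyde), and rotation about C5–C6 followed by syn β-hydride elimination of the C5–H rebuilds the exocyclic double bond. The closest known reaction type is the intramolecular Heck reaction, in particular 5-exo cyclisations and arylations of β-alkoxy acrylates (vinylogous carbonates). The dihydrofuran ring closes in the 5-exo-trig mode, the 6-endo attack at C6 being disfavoured by ring size and by the polarisation of the push–pull alkene, which makes C5 the electrophilic carbon. No stereocentre is formed: the cis C3=C4 geometry is carried in by the Z-iodide of 17, and the syn-addition/syn-elimination sequence should first give the Z isomer 22, whose donor–acceptor C5=C6 bond has a low rotational barrier and should equilibrate at 70 °C to the E isomer 23, in which the bulky chain lies next to the ring oxygen and not next to the C4–H. The selectivity the step needs is β-hydride elimination from C5 and not from the chain stereocentre attached to C6; the C5–H is allylic and α to oxygen, and its loss gives the fully conjugated dienyl ether. Silver carbonate removes iodide, so that the cationic pathway operates and the palladium hydride is quenched before it can re-add or migrate the 1,1-disubstituted alkene.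

Step 12
Reactants: 23 2-(trimethylsilyl)ethyl (2R,3S)-3-[(1E)-1-(5,5-dimethylfuran-2(5H)-ylidene)-2-oxoethyl]-5,5-diethoxy-2-[5-(2-methyl-1,3-dioxolan-2-yl)pent-1-en-2-yl]pentanoate
Product: 25 (2R,3S)-3-[(1E)-1-(5,5-dimethylfuran-2(5H)-ylidene)-2-oxoethyl]-5-oxo-2-(6-oxohept-1-en-2-yl)pentanoic acid (CNP0150297.1), via carboxylic acid 24 (not isolated)
Conditions: Bu4NF, THF, 0 → 25 °C; then 1 M HCl, THF/H2O, 25 °C
Reagents that add atoms: water O
Why: Fluoride-induced β-elimination cleaves the 2-(trimethylsilyl)ethyl ester without touching the α-centre, and mild aqueous acid then hydrolyses the diethyl acetal and the dioxolane, the vinylogous ester of the ring being expected to survive because its hydrolysis is reversible and it re-closes.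

**Compound list**

1 | 2-(3-chloropropyl)-2-methyl-1,3-dioxolane | CC1(CCCCl)OCCO1 | starting material
2 | diketene (4-methylideneoxetan-2-one) | C=C1CC(=O)O1 | starting material
3 | [3-(2-methyl-1,3-dioxolan-2-yl)propyl]magnesium chloride | CC1(CCC[Mg]Cl)OCCO1 | intermediate
4 | 3-methylidene-6-(2-methyl-1,3-dioxolan-2-yl)hexanoic acid | C=C(CCCC1(C)OCCO1)CC(=O)O | intermediate
5 | (S)-but-3-en-2-ol | C[C@H](O)C=C | starting material
6 | 4,4-diethoxybut-1-ene | C=CCC(OCC)OCC | starting material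
7 | (2S,3E)-6,6-diethoxyhex-3-en-2-ol | C[C@H](O)/C=C/CC(OCC)OCC | intermediate
8 | (2S,3E)-6,6-diethoxyhex-3-en-2-yl 3-methylidene-6-(2-methyl-1,3-dioxolan-2-yl)hexanoate | C=C(CCCC1(C)OCCO1)CC(=O)O[C@@H](C)/C=C/CC(OCC)OCC | intermediate
9 | (1Z)-1-{[(2S,3E)-6,6-diethoxyhex-3-en-2-yl]oxy}-3-methylidene-6-(2-methyl-1,3-dioxolan-2-yl)-1-(trimethylsilyloxy)hex-1-ene | C=C(CCCC1(C)OCCO1)/C=C(\O[Si](C)(C)C)O[C@@H](C)/C=C/CC(OCC)OCC | intermediate
10 | trimethylsilyl (2R,3R,4E)-3-(2,2-diethoxyethyl)-2-[5-(2-methyl-1,3-dioxolan-2-yl)pent-1-en-2-yl]hex-4-enoate | C=C(CCCC1(C)OCCO1)[C@H](C(=O)O[Si](C)(C)C)[C@H](CC(OCC)OCC)/C=C/C | intermediate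
11 | (2R,3R,4E)-3-(2,2-diethoxyethyl)-2-[5-(2-methyl-1,3-dioxolan-2-yl)pent-1-en-2-yl]hex-4-enoic acid | C=C(CCCC1(C)OCCO1)[C@H](C(=O)O)[C@H](CC(OCC)OCC)/C=C/C | intermediate
12 | 2-(trimethylsilyl)ethyl (2R,3R,4E)-3-(2,2-diethoxyethyl)-2-[5-(2-methyl-1,3-dioxolan-2-yl)pent-1-en-2-yl]hex-4-enoate | C=C(CCCC1(C)OCCO1)[C@H](C(=O)OCC[Si](C)(C)C)[C@H](CC(OCC)OCC)/C=C/C | intermediate
13 | 2-(trimethylsilyl)ethyl (2R,3R)-3-(2,2-diethoxyethyl)-2-[5-(2-methyl-1,3-dioxolan-2-yl)pent-1-en-2-yl]pent-4-enoate | C=C(CCCC1(C)OCCO1)[C@H](C(=O)OCC[Si](C)(C)C)[C@H](CC(OCC)OCC)C=C | intermediate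
14 | 2-(trimethylsilyl)ethyl (2R,3S)-5,5-diethoxy-2-[5-(2-methyl-1,3-dioxolan-2-yl)pent-1-en-2-yl]-3-(2-oxoethyl)pentanoate | C=C(CCCC1(C)OCCO1)[C@H](C(=O)OCC[Si](C)(C)C)[C@H](CC(OCC)OCC)CC=O | intermediate
15 | 2-(trimethylsilyl)ethyl (2R,3S)-3-[(E)-1-(dimethylamino)-3-oxoprop-1-en-2-yl]-5,5-diethoxy-2-[5-(2-methyl-1,3-dioxolan-2-yl)pent-1-en-2-yl]pentanoate | C=C(CCCC1(C)OCCO1)[C@H](C(=O)OCC[Si](C)(C)C)[C@H](CC(OCC)OCC)/C(C=O)=C\N(C)C | intermediate
16 | ethyl (Z)-3-iodoacrylate | CCOC(=O)/C=C\I | starting material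
17 | (Z)-4-iodo-2-methylbut-3-en-2-ol | CC(C)(O)/C=C\I | intermediate
18 | 3-chloropropeniminium chloride derived from 15 (Cl–CH=C(R)–CH=NMe2+ Cl−, R = chain of 15) | C=C(CCCC1(C)OCCO1)[C@H](C(=O)OCC[Si](C)(C)C)[C@H](CC(OCC)OCC)C(C=[N+](C)C)=CCl.[Cl-] | intermediate
19 | sodium (Z)-4-iodo-2-methylbut-3-en-2-olate | CC(C)([O-])/C=C\I.[Na+] | intermediate
20 | 3-alkoxypropeniminium chloride (chloride of 18 replaced by the alkoxide of 17) | C=C(CCCC1(C)OCCO1)[C@H](C(=O)OCC[Si](C)(C)C)[C@H](CC(OCC)OCC)C(C=[N+](C)C)=COC(C)(C)/C=C\I.[Cl-] | intermediate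
21 | 2-(trimethylsilyl)ethyl (2R,3S)-5,5-diethoxy-3-[(E)-1-{[(3Z)-4-iodo-2-methylbut-3-en-2-yl]oxy}-3-oxoprop-1-en-2-yl]-2-[5-(2-methyl-1,3-dioxolan-2-yl)pent-1-en-2-yl]pentanoate | C=C(CCCC1(C)OCCO1)[C@H](C(=O)OCC[Si](C)(C)C)[C@H](CC(OCC)OCC)/C(C=O)=C\OC(C)(C)/C=C\I | intermediate
22 | 2-(trimethylsilyl)ethyl (2R,3S)-3-[(1Z)-1-(5,5-dimethylfuran-2(5H)-ylidene)-2-oxoethyl]-5,5-diethoxy-2-[5-(2-methyl-1,3-dioxolan-2-yl)pent-1-en-2-yl]pentanoate | C=C(CCCC1(C)OCCO1)[C@H](C(=O)OCC[Si](C)(C)C)[C@H](CC(OCC)OCC)/C(C=O)=C1\C=CC(C)(C)O1 | intermediate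
23 | 2-(trimethylsilyl)ethyl (2R,3S)-3-[(1E)-1-(5,5-dimethylfuran-2(5H)-ylidene)-2-oxoethyl]-5,5-diethoxy-2-[5-(2-methyl-1,3-dioxolan-2-yl)pent-1-en-2-yl]pentanoate | C=C(CCCC1(C)OCCO1)[C@H](C(=O)OCC[Si](C)(C)C)[C@H](CC(OCC)OCC)/C(C=O)=C1/C=CC(C)(C)O1 | intermediate
24 | (2R,3S)-3-[(1E)-1-(5,5-dimethylfuran-2(5H)-ylidene)-2-oxoethyl]-5,5-diethoxy-2-[5-(2-methyl-1,3-dioxolan-2-yl)pent-1-en-2-yl]pentanoic acid | C=C(CCCC1(C)OCCO1)[C@H](C(=O)O)[C@H](CC(OCC)OCC)/C(C=O)=C1/C=CC(C)(C)O1 | intermediate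
25 | (2R,3S)-3-[(1E)-1-(5,5-dimethylfuran-2(5H)-ylidene)-2-oxoethyl]-5-oxo-2-(6-oxohept-1-en-2-yl)pentanoic acid (CNP0150297.1) | C=C(CCCC(C)=O)[C@H](C(=O)O)[C@H](CC=O)/C(C=O)=C1/C=CC(C)(C)O1 | target

**Step count.** Total: 12 steps. Longest linear sequence: 10 steps (steps 1, 3, 4, 5, 6, 7, 8, 10, 11, 12).

**Steps most likely to fail**

Step 11 (Heck cyclisation). β-Hydride elimination may take the hydrogen of the chain stereocentre attached to C6 instead of the C5 hydrogen, which would move the double bond out of conjugation with the ring oxygen and erase that stereocentre. Zerovalent palladium may also ionise the tertiary allylic C2–O1 bond of substrate or product, and the Z-to-E equilibration of the exocyclic alkene may stay incomplete. Fallback: setting out from 21, a tin-hydride radical cyclisation (Bu3SnH, Et3B/air, toluene, 0 °C) should add the alkenyl radical 5-exo-trig to C5 of the β-alkoxy enal and give 2-(trimethylsilyl)ethyl (2R,3R)-3-[1-(5,5-dimethyl-2,5-dihydrofuran-2-yl)-2-oxoethyl]-5,5-diethoxy-2-[5-(2-methyl-1,3-dioxolan-2-yl)pent-1-en-2-yl]pentanoate F1 as a mixture of epimers at the two new sp3 carbons. Oxidative C–H cleavage with DDQ (1,2-dichloroethane, 2,6-dichloropyridine, 40 °C) should then abstract hydride from the allylic ether C5–H, and loss of the α-formyl proton from the oxocarbenium ion returns to 23. This sequence still closes the ring at C4–C5, and the double bond can only form towards C5.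

Step 10 (tertiary enol ether). Hydrolysis of the alkoxyiminium salt may expel the hindered tertiary alkoxide instead of dimethylamine, which would return the malonaldehyde, and the alkoxide may dehydroiodinate the Z-iodoalkene. Fallback: setting out from 15, hydrolysis (1 M NaOH, THF, 0 °C; then NaH2PO4) should give 2-(trimethylsilyl)ethyl (2R,3S)-5,5-diethoxy-3-(1-hydroxy-3-oxoprop-1-en-2-yl)-2-[5-(2-methyl-1,3-dioxolan-2-yl)pent-1-en-2-yl]pentanoate F2 (enol form of the malonaldehyde). Copper-catalysed propargylic etherification with methyl 2-methylbut-3-yn-2-yl carbonate (CuCl2, DBU, MeCN, 0 °C) should alkylate the acidic enol oxygen and give 2-(trimethylsilyl)ethyl (2R,3S)-5,5-diethoxy-3-{(E)-1-[(2-methylbut-3-yn-2-yl)oxy]-3-oxoprop-1-en-2-yl}-2-[5-(2-methyl-1,3-dioxolan-2-yl)pent-1-en-2-yl]pentanoate F3. Iodination of the terminal alkyne (N-iodosuccinimide, AgNO3, acetone) should give 2-(trimethylsilyl)ethyl (2R,3S)-5,5-diethoxy-3-{(E)-1-[(4-iodo-2-methylbut-3-yn-2-yl)oxy]-3-oxoprop-1-en-2-yl}-2-[5-(2-methyl-1,3-dioxolan-2-yl)pent-1-en-2-yl]pentanoate F4. Cis-reduction of the iodoalkyne with diimide (2-nitrobenzenesulfonyl hydrazide, Et3N, THF/i-PrOH) returns to 21.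

Step 7 (aldehyde-selective Wacker oxidation). Markovnikov oxypalladation may give the methyl ketone, and the Lewis-acidic copper and palladium chlorides may cleave the diethyl acetal, after which the two aldehyde arms could no longer be told apart. Fallback: setting out from 13, hydroboration with disiamylborane (Sia2BH, THF, 0 °C; NaBO3·4H2O work-up), which prefers the monosubstituted vinyl group over the hindered 1,1-disubstituted alkene, should give 2-(trimethylsilyl)ethyl (2R,3S)-5,5-diethoxy-3-(2-hydroxyethyl)-2-[5-(2-methyl-1,3-dioxolan-2-yl)pent-1-en-2-yl]pentanoate F5. Dess–Martin oxidation (CH2Cl2, NaHCO3, 0 → 25 °C) returns to 14.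

**Further compounds**

F1 | step 11 | 2-(trimethylsilyl)ethyl (2R,3R)-3-[1-(5,5-dimethyl-2,5-dihydrofuran-2-yl)-2-oxoethyl]-5,5-diethoxy-2-[5-(2-methyl-1,3-dioxolan-2-yl)pent-1-en-2-yl]pentanoate (epimers at the two new centres) | C=C(CCCC1(C)OCCO1)[C@H](C(=O)OCC[Si](C)(C)C)[C@H](CC(OCC)OCC)C(C=O)C1C=CC(C)(C)O1
F2 | step 10 | 2-(trimethylsilyl)ethyl (2R,3S)-5,5-diethoxy-3-(1-hydroxy-3-oxoprop-1-en-2-yl)-2-[5-(2-methyl-1,3-dioxolan-2-yl)pent-1-en-2-yl]pentanoate | C=C(CCCC1(C)OCCO1)[C@H](C(=O)OCC[Si](C)(C)C)[C@H](CC(OCC)OCC)C(C=O)=CO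
F3 | step 10 | 2-(trimethylsilyl)ethyl (2R,3S)-5,5-diethoxy-3-{(E)-1-[(2-methylbut-3-yn-2-yl)oxy]-3-oxoprop-1-en-2-yl}-2-[5-(2-methyl-1,3-dioxolan-2-yl)pent-1-en-2-yl]pentanoate | C=C(CCCC1(C)OCCO1)[C@H](C(=O)OCC[Si](C)(C)C)[C@H](CC(OCC)OCC)/C(C=O)=C\OC(C)(C)C#C
F4 | step 10 | 2-(trimethylsilyl)ethyl (2R,3S)-5,5-diethoxy-3-{(E)-1-[(4-iodo-2-methylbut-3-yn-2-yl)oxy]-3-oxoprop-1-en-2-yl}-2-[5-(2-methyl-1,3-dioxolan-2-yl)pent-1-en-2-yl]pentanoate | C=C(CCCC1(C)OCCO1)[C@H](C(=O)OCC[Si](C)(C)C)[C@H](CC(OCC)OCC)/C(C=O)=C\OC(C)(C)C#CI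
F5 | step 7 | 2-(trimethylsilyl)ethyl (2R,3S)-5,5-diethoxy-3-(2-hydroxyethyl)-2-[5-(2-methyl-1,3-dioxolan-2-yl)pent-1-en-2-yl]pentanoate | C=C(CCCC1(C)OCCO1)[C@H](C(=O)OCC[Si](C)(C)C)[C@H](CC(OCC)OCC)CCO
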